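The minute is the wrong unit for the next flask, so count lifetimes instead. The blue run repeats the teal charge with more catalyst, and you have to decide what that extra catalyst can buy at a stop of 14 min.

| flask | starting material | partner | catalyst | time |
|---|---|---|---|---|
| grey | 0.100 M | 0.200 M | 0.00100 M |  |
| violet | 0.0500 M | 0.150 M | 0.00100 M |  |
| green | 0.100 M | 0.300 M | 0.00100 M |  |
| teal | 0.300 M | 0.200 M | 0.00100 M |  |
| blue | 0.300 M | 0.200 M | 0.00300 M | 14 min |

- grey run (time / min: [target] / M): 0.56: 0.0056; 1.3: 0.0142; 2.8: 0.0248; 6.3: 0.0523; 14: 0.0851
- violet run (time / min: [target] / M): 0.56: 0.0021; 1.3: 0.0080; 2.8: 0.0162; 6.3: 0.0298; 14: 0.0428
- green run (time / min: [target] / M): 0.56: 0.0048; 1.3: 0.0124; 2.8: 0.0239; 6.3: 0.0485; 14: 0.0782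
- teal run (time / min: [target] / M): 0.56: 0.0128; 1.3: 0.0301; 2.8: 0.0684; 6.3: 0.1345; 14: 0.2008

(readings scatter by 0.001 M)

- reaction order in [partner] at the outset, round the charge of the grey run, defined at two percent of the starting material turned into target
- reaction order in [starting material] at the outset, round the charge of the grey run, defined at two percent of the starting material turned into target (one fixed amount of target, the same in the runs compared)
- the violet run starts with 0.0500 M less of starting material and of partner than the grey run, and with no target. Compared where both hold the same amount of starting material, once fifteen percent of what the violet run was charged with has turned into target, is the violet run faster, slower or alike (within a tenth)?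
- target in the blue run at 14 min, as a share of the starting material charged

- Overall: starting material + partner -> target, with catalyst as catalyst.
- Constant volume, constant temperature.
- Bound and free are read together.
- An order is taken over about fifteen percent of the charge, up and down.

In the teal run the partner is the limiting reagent, 0.200 M against 0.300 M of starting material. One target forms per partner, so the ceiling is 66.7% of the starting material charged. Whether the blue run reaches that ceiling hangs on time. By my reading of the teal run, the partner left falls from 0.132 M at 2.8 min to 0.0655 M at 6.3 min, which gives 5.02 min for τ, the lifetime, meaning the time in which what is left of the limiting reagent falls by a factor of e.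

By that count the teal run has 2.79 lifetimes at 14 min, which would leave 0.0123 M of partner. Its last reading of 0.2008 M of target is more than that count allows and stands at the partner charge within the scatter of 0.001 M, so τ errs towards too much left. I assume the rate goes in proportion to catalyst, which I cannot test because the earlier runs share one charge of 0.00100 M. The blue run, with 3.00 times the catalyst of the teal run, then gets N = 8.37 lifetimes, leaving about 4.62 × 10⁻⁵ M of partner, far below the scatter. My reckoning for the blue run is therefore 66.7%, and I would charge it expecting no more target than the teal run gave.

The forecast gave −0.25 for the order in partner, 0.85 for the order in starting material, alike for the violet comparison and 66.7% for the blue run, holding that blue, “with more catalyst, should also be finished”.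

The blue run gives 66.7%, the orders at the outset are −0.27 in partner and 0.87 in starting material, and violet and grey are alike.

    catalyst + starting material → catalyst-substrate complex (460.2 M⁻¹ min⁻¹)
    catalyst-substrate complex + partner → target + catalyst (1752 M⁻¹ min⁻¹)
    catalyst + partner ⇌ idle catalyst-reagent complex, settled at all times (61.60 M⁻¹)
    2 partner ⇌ idle reagent dimer, settled at all times (42.90 M⁻¹)

At a reckoned 8.37 lifetimes, the figure for the blue run reports the partner charge, not the rate law. The pairing of catalyst with partner moves the order in partner from 0.21 to −0.27, yet taking it away leaves the blue run at 66.7%. In the green run starting material is the limiting reagent, and the half-time of 6.78 min gives τ = 9.79 min. That makes 1.43 lifetimes at 14 min and 0.0761 M of target, where the green run reads 0.0782 M.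

(All runs are calculated with constants of no real substance, noise included.)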